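**Retrosynthetic overview**

1. The C8 ester (bought (R)-2-methylbutanoic acid) and the free O1/O8 hydroxyls are unveiled last from a diisopropylsilaketal that bridges O1 and O8.
2. Feature used: the carbocycle is a (Z,Z)-cyclodeca-1,6-diene (C1–C10) whose trisubstituted alkenes C4=C5 and C9=C10 each lie between two oxygenated allylic carbons (C3/C6 and C1/C8), with O6, C11 and O8 all-cis on C6–C7–C8. Cutting both alkenes and joining C5 to C9 gives a cis-fused cyclopentene γ-lactone (ring C5–C6–C7–C8–C9) plus a 2,6-dimethylhepta-1,6-diene-3,5-diol unit (C10–C1–C2–C3–C4).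
3. Key disconnection: ring-rearrangement metathesis of the O1–Si–O8 tethered pair, which opens the cyclopentene and forms C9=C10 and C4=C5.
4. Halves: the all-cis hydroxy methylene lactone comes from a bought bicyclic lactone (α-methylenation, epoxide/selenide transposition, oxidation, Luche reduction); the anti-diol monoacetate comes from methacrolein and 3-methylbut-3-en-2-one (Ipc2BCl aldol, Evans–Tishchenko reduction).
5. Ring order: γ-lactone (bought, fused to the cyclopentene); then in the key step the cyclopentene is opened, the seven-membered dioxasilepine closed and the ten-membered carbocycle closed; the dioxasilepine is cleaved afterwards.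

Key step: step 11

Remark on numbering: compounds 18–26 carry germacrane numbers (ring C1–C10, lactone C11–C13, C14 on C10, C15 on C4). The bicyclic lactones 1–10 carry 2-oxabicyclo[3.3.0]octane numbers (C1 = future C6, C5 = future C7, C6 = future C8, C7 = future C9, C8 = future C5, C4 = future C11).

Assumption: the (+)-Ipc2BCl enolate of a methyl ketone is taken to attack the Si face of methacrolein. The C3 configuration of 15 would be checked by Mosher ester analysis and the antipodal borane used if the sense were opposite.

**Route**

Step 1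
Reactants: 1 (1S,5R)-2-oxabicyclo[3.3.0]oct-6-en-3-one
Product: 2 4-exo-[(dimethylamino)methyl]-2-oxabicyclo[3.3.0]oct-6-en-3-one (ring-fusion configuration of 1)
Conditions: LiN(iPr)2, THF, −78 °C; CH2=NMe2+ I−, −78 °C to rt
Reagents that add atoms: dimethylmethyleneiminium iodide (Eschenmoser's salt) C=[N+](C)C.[I-]
Why: Mannich reaction of the lactone lithium enolate with Eschenmoser's salt; the electrophile should enter from the convex face of the cis-fused bicycle, and the new C4 centre is of no consequence because step 2 removes it.

Step 2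
Reactants: 2 4-exo-[(dimethylamino)methyl] lactone
Product: 4 4-methylene-2-oxabicyclo[3.3.0]oct-6-en-3-one (ring-fusion configuration of 1), via trimethylammonium iodide 3 (not isolated)
Conditions: MeI, MeOH, rt; then NaHCO3, H2O/CH2Cl2, rt
Reagents that add atoms: none
Why: Exhaustive N-methylation followed by E1cB (Hofmann-type) loss of trimethylamine should give the α-methylene lactone under bicarbonate conditions too mild to move the exocyclic alkene into the ring.

Step 3
Reactants: 4 4-methylene-2-oxabicyclo[3.3.0]oct-6-en-3-one
Product: 5 6,7-exo-epoxy-4-methylene-2-oxabicyclo[3.3.0]octan-3-one (epoxide oxygen on the convex face, anti to the lactone ring)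
Conditions: mCPBA, NaHCO3, CH2Cl2, 0 °C to rt
Reagents that add atoms: 3-chloroperbenzoic acid O=C(OO)c1cccc(Cl)c1
Why: Prilezhaev epoxidation should take the electron-rich cyclopentene from its open convex face and leave the electron-poor methylene lactone untouched.

Step 4
Reactants: 5 exo-epoxide
Product: 6 6-exo-hydroxy-7-endo-phenylseleno-4-(phenylselenomethyl)-2-oxabicyclo[3.3.0]octan-3-one (trans hydroxy selenide; C4 epimers)
Conditions: (PhSe)2 (1.3 equiv), NaBH4 (2.5 equiv), EtOH, rt; then 5, 0 to 60 °C
Reagents that add atoms: diphenyl diselenide c1ccc(cc1)[Se][Se]c1ccccc1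
Why: The benzeneselenolate (as its ethoxyborate complex) should open the epoxide anti at C7, the carbon remote from the ring fusion (C6 is screened on the concave side by the lactone α-carbon), and add 1,4 to the methylene lactone, which is thereby masked; the C4 epimers converge in step 5.

Step 5
Reactants: 6 bis-selenide
Product: 8 6-exo-hydroxy-4-methylene-2-oxabicyclo[3.3.0]oct-7-en-3-one (hydroxyl trans to the lactone ring), via bis-selenoxide 7 (not isolated)
Conditions: H2O2 (30 %), pyridine, THF, 0 °C to rt
Reagents that add atoms: none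
Why: Selenide oxidation and syn-elimination: the ring selenoxide should eliminate away from the carbinol carbon toward the C8 methylene to give the transposed allylic alcohol, and the side-chain selenoxide has only the C4 hydrogen available and restores the exocyclic methylene.

Step 6
Reactants: 8 exo-allylic alcohol
Product: 9 cis-4-methylene-2-oxabicyclo[3.3.0]oct-7-ene-3,6-dione
Conditions: Dess–Martin periodinane, NaHCO3, CH2Cl2, 0 °C
Reagents that add atoms: none
Why: Dess–Martin oxidation under buffered, non-basic conditions should give the enone without enolization at the ring-fusion carbon, which would draw the exocyclic alkene into conjugation; the enone is used directly.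

Step 7
Reactants: 9 enone
Product: 10 all-cis-6-hydroxy-4-methylene-2-oxabicyclo[3.3.0]oct-7-en-3-one (6-endo hydroxyl, cis to O2 and C4)
Conditions: NaBH4, CeCl3·7H2O, MeOH, −78 °C; acetone, then pH 7 buffer
Reagents that add atoms: none
Why: Luche 1,2-reduction in which hydride should attack C6 from the convex face, anti to the neighbouring lactone α-carbon, so the hydroxyl ends cis to O2 and C4; the low temperature spares the methylene lactone, and the product is kept neutral and used the same day because translactonization onto the new hydroxyl would convert it into its mirror image.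

Step 8
Reactants: 11 3-methylbut-3-en-2-one; 12 methacrolein
Product: 15 (S)-5-hydroxy-2,6-dimethylhepta-1,6-dien-3-one, via enol borinate 13 (not isolated), via boron aldolate 14 (not isolated)
Conditions: (+)-Ipc2BCl, Et3N, Et2O, 0 °C; 12, −78 to −20 °C; H2O2, pH 7 buffer, MeOH, 0 °C
Reagents that add atoms: none
Why: Diisopinocampheylboron-mediated methyl ketone aldol: only the methyl group of 11 can be enolized, and the chiral enol borinate is expected to add to the Si face of methacrolein and set C3 as S; any minor enantiomer would leave later as a diastereomer of 18.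

Step 9
Reactants: 15 (S)-β-hydroxy enone
Product: 16 (3S,5S)-5-hydroxy-2,6-dimethylhepta-1,6-dien-3-yl acetate (anti-1,3-diol monoacetate)
Conditions: SmI2 (0.3 equiv), MeCHO (8 equiv), THF, −10 °C
Reagents that add atoms: acetaldehyde CC=O
Why: Evans–Tishchenko reduction: the samarium-bound hemiacetal formed from acetaldehyde on the C3 hydroxyl delivers hydride to the ketone through a chair-like six-membered transition state, which sets C1 1,3-anti (S) and leaves the acetate on O3; acetyl migration between the two oxygens is degenerate because the parent diol is C2-symmetric.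

Step 10
Reactants: 16 anti-diol monoacetate; 10 all-cis hydroxy methylene lactone
Product: 18 mixed diisopropylsilaketal linking the lactone hydroxyl (future O8) to the free hydroxyl of 16 (future O1), via chlorosilyl ether 17 (not isolated)
Conditions: 16 (1.3 equiv), iPr2SiCl2 (1.3 equiv), imidazole, CH2Cl2, 0 °C; then 10, imidazole, DMF, 0 °C to rt
Reagents that add atoms: dichlorodiisopropylsilane CC(C)[Si](Cl)(Cl)C(C)C
Why: Stepwise substitution at silicon: the isopropyl groups should stop the first silylation at the monoalkoxy chlorosilane, which then silylates 10 under imidazole catalysis faster than 10 can translactonize; no stereocentre is touched.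

Step 11
Reactants: 18 mixed diisopropylsilaketal
Product: 21 (1S,3S,4Z,9Z)-3-acetoxy-1,8-O-(diisopropylsilanediyl)germacra-4,9,11(13)-trien-12,6-olide (6,7-cis lactone; O6/C11/O8 all-cis), via ring-opened tetraene 19 (not isolated), via dioxasilepine triene 20 (not isolated)
Conditions: (H2IMes)(PCy3)Cl2Ru=CHPh (second-generation Grubbs catalyst, 15 mol % in two portions), 1,4-benzoquinone (30 mol %), toluene, 1 mM, C2H4 (1 atm), 40 °C, 1 h; then Ar sparge, 100 °C
Reagents that add atoms: none
Why: Proposed new method: a Ru methylidene adds to the open convex face of the cis-disubstituted cyclopentene C5=C9 and cycloreverts to a C9 alkylidene carrying a C6 vinyl group (under ethylene in equilibrium with tetraene 19); the O8–Si–O1 tether then delivers the C10 isopropenyl group in a ring-closing metathesis that forms the seven-membered dioxasilepine (20), and the C6 vinyl group finally closes onto the C4 isopropenyl group with loss of ethylene to give the ten-membered carbocycle. The closest known reaction types are ring-rearrangement metathesis of cis-3,5-disubstituted cyclopentenes bearing tethered alkenes and silicon-tethered ring-closing metathesis to Z-trisubstituted 2-ene-1,4-diol silaketals; closing a ten-membered carbocycle at a trisubstituted alkene inside the same cascade is unproven. Ring closures: the dioxasilepine by tether-directed seven-membered RCM at C9=C10, the carbocycle by ten-membered RCM at C4=C5 onto the existing cis-fused lactone, the cyclopentene being consumed. No stereocentre is created, but both new alkenes must be Z: C9=C10 because an E alkene cannot sit in the seven-membered ring, C4=C5 because the cis-lactone/dioxasilepine scaffold and the low strain of a Z,Z-cyclodeca-1,6-diene should favour the cis closure. The C9–C10/C5–C4 pairing is secured by the tether (the alternative closures would be nine- or eleven-membered), ring opening is pulled forward because the trisubstituted products do not re-enter metathesis, the electron-poor 1,1-disubstituted methylene lactone could only close a cyclobutene and stays a spectator, and millimolar dilution holds back dimerization through the vinyl group.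

Step 12
Reactants: 21 tricyclic silaketal
Product: 22 (1S,3S,4Z,9Z)-3-acetoxy-1,8-dihydroxygermacra-4,9,11(13)-trien-12,6-olide
Conditions: HF·pyridine, pyridine, THF, 0 °C to rt
Reagents that add atoms: none
Why: Fluoride-assisted cleavage of both Si–O bonds of the dialkoxysilane under buffered acidic conditions that should leave acetate, lactone and allylic alcohols intact; no base is present, so acetyl migration from O3 to O1 is not expected.

Step 13
Reactants: 22 1,8-diol
Product: 23 1-O-triethylsilyl ether of 22 (C8 hydroxyl free)
Conditions: Et3SiCl (1.05 equiv), imidazole, CH2Cl2, −40 to −20 °C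
Reagents that add atoms: chlorotriethylsilane CC[Si](Cl)(CC)CC
Why: Kinetic monosilylation: the C1 hydroxyl, flanked by the C2 methylene, is expected to react faster than the C8 hydroxyl, which is flanked by the tertiary C7 and lies on the concave side beside the cis-fused lactone.

Step 14
Reactants: 23 1-O-triethylsilyl ether; 24 (R)-2-methylbutanoic acid
Product: 25 1-O-triethylsilyl 8-O-[(R)-2-methylbutanoyl] derivative
Conditions: DCC, DMAP (0.2 equiv), CH2Cl2, 0 °C to rt
Reagents that add atoms: none
Why: Steglich esterification of the only free hydroxyl; with catalytic DMAP at low temperature the non-activated α-stereocentre of the acid should not racemize.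

Step 15
Reactants: 25 silyl ether ester
Product: 26 (1S,3S,4Z,9Z)-3-acetoxy-1-hydroxy-8-[(R)-2-methylbutanoyloxy]germacra-4,9,11(13)-trien-12,6-olide (CNP0282531.1)
Conditions: HF·pyridine, pyridine, THF, 0 °C
Reagents that add atoms: none
Why: Selective cleavage of the triethylsilyl ether with buffered HF·pyridine; the three esters are stable and the absence of base avoids acyl migration.

**Compound list**

1 | (1S,5R)-2-oxabicyclo[3.3.0]oct-6-en-3-one | C1C(=O)O[C@H]2CC=C[C@@H]12 | starting material
2 | 4-exo-[(dimethylamino)methyl]-2-oxabicyclo[3.3.0]oct-6-en-3-one | CN(C)C[C@@H]1C(=O)O[C@H]2CC=C[C@@H]12 | intermediate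
3 | trimethylammonium iodide of 2 | C[N+](C)(C)C[C@@H]1C(=O)O[C@H]2CC=C[C@@H]12.[I-] | intermediate (not isolated)
4 | 4-methylene-2-oxabicyclo[3.3.0]oct-6-en-3-one | C=C1C(=O)O[C@H]2CC=C[C@@H]12 | intermediate
5 | 6,7-exo-epoxy-4-methylene-2-oxabicyclo[3.3.0]octan-3-one | C=C1C(=O)O[C@H]2C[C@@H]3O[C@@H]3[C@@H]12 | intermediate
6 | 6-exo-hydroxy-7-endo-phenylseleno-4-(phenylselenomethyl)-2-oxabicyclo[3.3.0]octan-3-one (C4 epimers) | c1ccccc1[Se]CC1C(=O)O[C@H]2C[C@@H]([Se]c3ccccc3)[C@H](O)[C@@H]12 | intermediate
7 | bis-selenoxide of 6 | O=[Se](c1ccccc1)CC1C(=O)O[C@H]2C[C@@H]([Se](=O)c3ccccc3)[C@H](O)[C@@H]12 | intermediate (not isolated)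
8 | 6-exo-hydroxy-4-methylene-2-oxabicyclo[3.3.0]oct-7-en-3-one | C=C1C(=O)O[C@H]2C=C[C@H](O)[C@@H]12 | intermediate
9 | cis-4-methylene-2-oxabicyclo[3.3.0]oct-7-ene-3,6-dione | C=C1C(=O)O[C@H]2C=CC(=O)[C@@H]12 | intermediate
10 | all-cis-6-hydroxy-4-methylene-2-oxabicyclo[3.3.0]oct-7-en-3-one | C=C1C(=O)O[C@H]2C=C[C@@H](O)[C@@H]12 | intermediate
11 | 3-methylbut-3-en-2-one | CC(=O)C(C)=C | starting material
12 | methacrolein | C=C(C)C=O | starting material
13 | 2-[(diisopinocampheylboryl)oxy]-3-methylbuta-1,3-diene (Ipc from (−)-α-pinene) | C=C(C)C(=C)OB([C@H]1C[C@H]2C[C@@H]([C@@H]1C)C2(C)C)[C@H]1C[C@H]2C[C@@H]([C@@H]1C)C2(C)C | intermediate (not isolated)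
14 | diisopinocampheylboron aldolate of 15 | C=C(C)[C@@H](OB([C@H]1C[C@H]2C[C@@H]([C@@H]1C)C2(C)C)[C@H]1C[C@H]2C[C@@H]([C@@H]1C)C2(C)C)CC(=O)C(C)=C | intermediate (not isolated)
15 | (S)-5-hydroxy-2,6-dimethylhepta-1,6-dien-3-one | C=C(C)[C@@H](O)CC(=O)C(C)=C | intermediate
16 | (3S,5S)-5-hydroxy-2,6-dimethylhepta-1,6-dien-3-yl acetate | C=C(C)[C@@H](OC(C)=O)C[C@H](O)C(C)=C | intermediate
17 | chlorodiisopropylsilyl ether of 16 | C=C(C)[C@@H](OC(C)=O)C[C@H](O[Si](Cl)(C(C)C)C(C)C)C(C)=C | intermediate (not isolated)
18 | mixed diisopropylsilaketal of 10 (O8) and 16 (O1) | C=C1C(=O)O[C@H]2C=C[C@@H](O[Si](C(C)C)(C(C)C)O[C@@H](C[C@H](OC(C)=O)C(C)=C)C(C)=C)[C@@H]12 | intermediate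
19 | ring-opened tetraene (C6 vinyl, C8 vinyl, acyclic silaketal) | C=C1C(=O)O[C@@H](C=C)[C@H]1[C@@H](C=C)O[Si](C(C)C)(C(C)C)O[C@@H](C[C@H](OC(C)=O)C(C)=C)C(C)=C | intermediate (not isolated)
20 | dioxasilepine triene (Z-C9=C10 in the seven-membered ring, C6 vinyl, C3 isopropenyl) | C=C1C(=O)O[C@@H](C=C)[C@H]1[C@H]2/C=C(C)\[C@H](C[C@H](OC(C)=O)C(C)=C)O[Si](C(C)C)(C(C)C)O2 | intermediate (not isolated)
21 | (1S,3S,4Z,9Z)-3-acetoxy-1,8-O-(diisopropylsilanediyl)germacra-4,9,11(13)-trien-12,6-olide | C=C1C(=O)O[C@H]2/C=C(/C)[C@@H](OC(C)=O)C[C@H](O[Si](C(C)C)(C(C)C)O3)/C(C)=C\[C@@H]3[C@@H]12 | intermediate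
22 | (1S,3S,4Z,9Z)-3-acetoxy-1,8-dihydroxygermacra-4,9,11(13)-trien-12,6-olide | C=C1C(=O)O[C@H]2/C=C(/C)[C@@H](OC(C)=O)C[C@H](O)/C(C)=C\[C@@H](O)[C@@H]12 | intermediate
23 | 1-O-triethylsilyl ether of 22 | C=C1C(=O)O[C@H]2/C=C(/C)[C@@H](OC(C)=O)C[C@H](O[Si](CC)(CC)CC)/C(C)=C\[C@@H](O)[C@@H]12 | intermediate
24 | (R)-2-methylbutanoic acid | CC[C@@H](C)C(=O)O | starting material
25 | 1-O-triethylsilyl 8-O-[(R)-2-methylbutanoyl] derivative | C=C1C(=O)O[C@H]2/C=C(/C)[C@@H](OC(C)=O)C[C@H](O[Si](CC)(CC)CC)/C(C)=C\[C@@H](OC(=O)[C@H](C)CC)[C@@H]12 | intermediate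
26 | CNP0282531.1 | C=C1C(=O)O[C@H]2/C=C(/C)[C@@H](OC(C)=O)C[C@H](O)/C(C)=C\[C@@H](OC(=O)[C@H](C)CC)[C@@H]12 | target

**Step count**

Total: 15 steps. Longest linear sequence: 13 steps (1 to 26 through steps 1–7 and 10–15); the diol half takes 2 steps (8, 9) and joins at step 10.

**Steps most likely to fail**

1. Step 11. The cascade may stall after ring opening and return 18, it may stop after the first closure and dimerize through the C6 vinyl group, or it may close C4=C5 with E geometry. Fallback: the one-pot cascade is given up for two separately known metathesis operations with isolation in between.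
   - From 18, the tether-relayed ring opening and seven-membered closure is run alone with (H2IMes)(PCy3)Cl2Ru=CHPh under C2H4 (1 atm) in CH2Cl2 at 5 mM and 40 °C and stopped at the dioxasilepine triene 20, which is isolated. Ethylene keeps C5 as a free vinyl group, and since only a seven-membered ring closes the concentration can be higher.
   - Pure 20 is then cyclized in a dedicated medium-ring RCM at 0.5 mM with the molybdenum imido alkylidene Mo(=CHCMe2Ph)(=N-2,6-iPr2C6H3)[OCMe(CF3)2]2 in benzene at 60 °C under Ar sparge. This catalyst class handles 1,1-disubstituted alkenes better.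
   - The route is rejoined at 21.

2. Step 13. Silylation may occur at the C8 hydroxyl or at both hydroxyls. Fallback from 22, using an orthogonal silyl pair so that the regioisomer is also productive:
   - the 8-O-triethylsilyl regioisomer F1 (isolated from the same silylation) is silylated at O1 with TBSOTf and 2,6-lutidine (CH2Cl2, −78 °C) to the 1-O-TBS 8-O-TES bis-ether F2;
   - the triethylsilyl group is removed selectively (PPTS, MeOH/CH2Cl2, 0 °C) to give the 1-O-TBS 8-hydroxy compound F3;
   - Steglich esterification with 24 (DCC, DMAP, CH2Cl2) gives the 1-O-TBS 8-O-[(R)-2-methylbutanoyl] ester F4;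
   - HF·pyridine (THF, pyridine, 0 °C to rt) removes the TBS group and the route is rejoined at 26.

3. Step 4. The selenolate may attack the wrong epoxide carbon (C6 instead of C7), which after elimination would place the alkene toward the ring fusion; the same stretch also passes through the base-sensitive enone 9 and the translactonization-prone alcohol 10. Fallback: the oxygen is placed by iodolactonization, whose regiochemistry is fixed by ring size.
   - The hydroxy acid underlying 10 is meso apart from the choice of lactonized oxygen, so iodolactonization of material from 1 would lead into the mirror-image series. No numbered compound can therefore serve as the branch point, and the fallback sets out from the commercial enantiomer of 1, (1R,5S)-2-oxabicyclo[3.3.0]oct-6-en-3-one F5, used in place of 1.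
   - The conditions of steps 1 and 2 applied to F5 give the mirror-image Mannich base F6, its trimethylammonium iodide F7 and the mirror-image methylene lactone F8.
   - Saponification (LiOH, THF/H2O, 0 °C) gives the cis-hydroxy acrylic acid F9 as its salt, which is iodolactonized without acidification (KI, I2, NaHCO3, H2O/THF, 0 °C, dark). The carboxylate should close 5-exo onto the nearer alkene carbon, cis to the side chain, with iodine trans on future C5. This gives the iodo hydroxy lactone F10, in which the former lactone oxygen is now the free all-cis hydroxyl (future O8).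
   - F10 is silylated with chlorosilane 17 and imidazole as in step 10 to give the iodo silaketal F11.
   - Anti-elimination of HI with DBU (toluene, rt to 60 °C) can only use the C9 methylene hydrogens, because H6 is cis to iodine. It gives 18, where the route is rejoined; compounds 5–10 are by-passed and the free alcohol 10 never has to be handled.

**Further compounds**

F0 | step 11 | none | none
F1 | step 13 | 8-O-triethylsilyl ether of 22 (C1 hydroxyl free) | C=C1C(=O)O[C@H]2/C=C(/C)[C@@H](OC(C)=O)C[C@H](O)/C(C)=C\[C@@H](O[Si](CC)(CC)CC)[C@@H]12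
F2 | step 13 | 1-O-tert-butyldimethylsilyl 8-O-triethylsilyl bis-ether of 22 | C=C1C(=O)O[C@H]2/C=C(/C)[C@@H](OC(C)=O)C[C@H](O[Si](C)(C)C(C)(C)C)/C(C)=C\[C@@H](O[Si](CC)(CC)CC)[C@@H]12
F3 | step 13 | 1-O-tert-butyldimethylsilyl ether of 22 (C8 hydroxyl free) | C=C1C(=O)O[C@H]2/C=C(/C)[C@@H](OC(C)=O)C[C@H](O[Si](C)(C)C(C)(C)C)/C(C)=C\[C@@H](O)[C@@H]12
F4 | step 13 | 1-O-tert-butyldimethylsilyl 8-O-[(R)-2-methylbutanoyl] derivative | C=C1C(=O)O[C@H]2/C=C(/C)[C@@H](OC(C)=O)C[C@H](O[Si](C)(C)C(C)(C)C)/C(C)=C\[C@@H](OC(=O)[C@H](C)CC)[C@@H]12
F5 | step 4 | (1R,5S)-2-oxabicyclo[3.3.0]oct-6-en-3-one (bought) | C1C(=O)O[C@@H]2CC=C[C@H]12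
F6 | step 4 | enantiomer of 2 | CN(C)C[C@H]1C(=O)O[C@@H]2CC=C[C@H]12
F7 | step 4 | enantiomer of 3 | C[N+](C)(C)C[C@H]1C(=O)O[C@@H]2CC=C[C@H]12.[I-]
F8 | step 4 | enantiomer of 4 | C=C1C(=O)O[C@@H]2CC=C[C@H]12
F9 | step 4 | 2-(cis-5-hydroxycyclopent-2-en-1-yl)acrylic acid | C=C(C(=O)O)[C@H]1C=CC[C@H]1O
F10 | step 4 | all-cis 6-hydroxy-8-exo-iodo-4-methylene-2-oxabicyclo[3.3.0]octan-3-one (iodine trans to the lactone oxygen) | C=C1C(=O)O[C@H]2[C@H](I)C[C@@H](O)[C@@H]12
F11 | step 4 | diisopropylsilaketal of F10 and 16 | C=C1C(=O)O[C@H]2[C@H](I)C[C@@H](O[Si](C(C)C)(C(C)C)O[C@@H](C[C@H](OC(C)=O)C(C)=C)C(C)=C)[C@@H]12
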